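## The problem

The target, (3S)-3-(3-hydroxy-2,4,5-trimethoxyphenyl)-8-methoxychroman-7-ol (23), is an isoflavan: ring A is fused to the saturated oxygen heterocycle (ring C), and the pentasubstituted ring B sits on C3. Ring C contains only the sp3 carbons C2, C3 and C4, so the skeleton is a 1,2-diarylpropane whose C2 oxygen is tied back to ring A as O1. C3 is the only stereocentre, (S) by the order C2 > C1' > C4 > H. Nothing else in the molecule can relay chirality to it, so its configuration must come from a reagent, auxiliary or catalyst, and afterwards C3 must never sit next to a carbonyl group or in a double bond. Ring B carries four contiguous oxygens of which only O3', flanked by two methoxy groups, is a phenol, and ring A carries the 7-OH beside the 8-OMe. These oxygens must be distinguished from the methyl ethers when each ring is first built, and the position of C1' on ring B cannot be left to electrophilic substitution of an unsymmetrical arene. Both rings are very electron-rich: the free phenols oxidise easily, the arenes trap carbocations, and quinone oxidants attack the benzylic C–H bonds at C3 and C4, so the late steps must be neutral, reductive or mildly acidic. The feature that opens the synthesis is C3 itself: a methine bound to one hydrogen and to three different carbons, C2 (a CH2 carrying oxygen), C1' (an aryl carbon) and C4 (a benzylic CH2). That is the carbon of dichloromethane after both chlorides have been replaced, so C3 can be delivered to boron as a dichloromethyl carbenoid and take up C2 and C1' one after the other by 1,2-shifts, with boron left on C3 as the handle for C4.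

## Retrosynthesis

**23 from 22.** The last operation only frees the 3'-OH. A benzyl ether is chosen for this oxygen because it survives organolithium and Grignard reagents, base, fluoride and the acid used later, and because hydrogenolysis is neutral and cannot touch C3.

**22 from 21 (O1–C2).** Ring C is opened at the O1–C2 bond. Cutting C4–C4a in a ring closure would need an electrophilic cyclisation whose regiochemistry on ring A is not secured, and cutting O1–C8a would need a metal-catalysed aryl ether formation on a hindered arene. The O1–C2 cut leads to the phenol-alcohol 21, and the closure takes place at a CH2 carbon that is not stereogenic. It asks only for an intramolecular etherification that forms a six-membered ring.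

**21 from 20, and 20 from 16 and 19 (C4–C4a).** Compound 21 is the deprotected form of 20, in which the C2 oxygen is a 4-methoxybenzyl ether and the ring A oxygens are methoxymethyl ethers; all three fall in one acid step while the benzyl ether stays. The C4–C4a bond is cut next, which separates the two aromatic rings and makes the route convergent. The neighbouring cut, C3–C4, would call for a C3 enolate and would put the stereocentre next to a carbonyl group. The C4–C4a cut needs only the primary alkyltrifluoroborate 16 and the aryl bromide 19; C3 is one carbon away from boron and takes no part.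

**16 from 15, and 15 from 14 (C3–C4).** The trifluoroborate 16 is the activated form of the boronic ester 15. C4 is a single CH2 between C3 and boron, so 15 arises from the secondary boronic ester 14 by insertion of a chloromethyl carbenoid into the C3–B bond. This shift goes with retention at the migrating carbon, so the configuration set earlier is carried over. The boron atom that was used to build C3 thus also delivers C4 and the coupling handle.

**14 from 4 and 12 (C2–C3 and C3–C1', the key step).** In 14, C3 bears boron, C2 and C1'. Both carbon substituents are attached in one flask: LiCHCl2 inserts into the C2–B bond of the alkoxymethyl boronic ester 4 to give the α-chloro boronic ester 13, and the aryl Grignard reagent 12 then replaces the chloride. Against an enolate alkylation or an asymmetric hydrogenation, this cut offers a stereocentre that is never enolisable, a sense of induction that follows a firm rule, and a precursor (4) with one carbon and no stereocentre in the chain. The target needs (S) at C3. Because the aryl shift inverts and the aryl group ranks below the CH2O carbon, 13 must be (S), and by the established behaviour of C2-symmetric diol esters this requires the (R,R)-diol. The forward reaction must give high selectivity in the first shift, clean inversion in the second, and must tolerate the ether oxygen two atoms from boron.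

**4 from 3, and 3 from 1 and 2.** The 4-methoxybenzyloxy group is introduced by alkoxide displacement on the bromomethyl boronic ester 3, itself a 1,2-shift on boron. Compound 3 comes from the commercial trifluoroborate 1 and the diol 2, which is sold in both enantiomeric forms. The acid-labile ether is put on after the diol, because the diol exchange sets free acid.

**12 from 11, 11 from 10, 10 from 7, 7 from 6, 6 from 5 (ring B).** The Grignard reagent 12 comes from bromide 11. An unsymmetrical tetra-oxygenated benzene would brominate at two nearly equivalent positions, so the pattern is set by symmetry instead. 2,6-Dimethoxyphenol (5) is benzylated on the oxygen that will become the 3'-OH (6) and brominated twice at the two equivalent positions ortho and para to the methoxy groups (7). One of the two equivalent bromides is then exchanged for lithium, converted into the phenol 10 and methylated (11). No regiochemical choice is left open.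

**19 from 18, and 18 from 17 (ring A).** 2-Methoxyresorcinol (17) is protected on both oxygens (18), which keeps its symmetry, and brominated at the one kind of activated position (19). The oxygen ortho to bromine becomes O1; the other becomes the 7-OH, which is left free during ring closure because it cannot reach C2.

## Roads not taken

**Alternative 1: carbene C–H insertion, then opening of a dihydrobenzofuran.** The cut is C3–C4. Ring B would carry a diazoacetate at C1' and, on O2', the benzyl group of ring A (diazo ester A1). A chiral dirhodium tetracarboxylate such as Rh2(R-PTTL)4 would generate the carbene at C3, which inserts into the ether-activated benzylic C4–H bond and gives the cis-dihydrobenzofuran A2. Hydrogenolysis of the benzylic C4–O bond, methylation of the freed 2'-phenol, reduction of the ester to the C2 alcohol and closure of ring C would follow.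
- Merits: the stereocentre is set by a catalyst in small amount; C3–C4 forms in a step that joins both rings; no cryogenic organometallic step is needed. In these respects it is better than the plan adopted here.
- Weak points: in A2 and in every intermediate up to the ester reduction, C3 is benzylic and α to an ester, so the base needed to methylate O2' can erase the only stereocentre. Ring B must be built with two oxygens (O2' and O3') distinguished from the methyl ethers instead of one. Three kinds of phenol protecting group are needed.
- Comparison: the adopted plan uses a stoichiometric diol, but it is recovered, its sense of induction is fixed by rule, and C3 is never enolisable.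

**Alternative 2: ring B grown from a cyclobutenone.** The cut runs through ring B (C1'–C2' among others). Heating the 4-alkenyl-4-methoxycyclobutenone A3 opens the four-membered ring to a dienylketene, which closes by 6π electrocyclisation and tautomerises to the phenol A4. Methylation of O2' and removal of the isopropyl group from O3' would finish the synthesis.
- Merits: the substitution pattern of ring B is written into the four-membered ring, so no aromatic substitution has to be controlled. In this respect it is better than the five-step ring B sequence used here. The key step needs no reagent.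
- Weak points: the step does nothing for C3. A3 already contains the stereocentre, so a separate asymmetric synthesis of the chroman part must come first. During the thermolysis C3 is allylic to the dienylketene, so migration of the double bond can racemise it. The end game requires selective cleavage of one isopropyl ether beside four methyl ethers with a Lewis acid on a very electron-rich substrate.
- Comparison: the adopted plan pays more steps for ring B but obtains its pattern by symmetry and gets C3, C2–C3 and C3–C1' from one operation.

**Alternative 3: one-carbon insertion into a benzofuran.** The cuts are C2–C3 and C3–C4. The chlorodiazirine A5 would release an arylchlorocarbene that cyclopropanates the C2=C3 bond of the benzofuran A6; opening of the adduct with loss of chloride gives the 3-arylbenzopyrylium salt A7. Partial reduction and asymmetric hydrogenation of the C3=C4 double bond, for example with an [Ir(cod)(phosphine–oxazoline)]BArF catalyst, would then set C3.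
- Merits: the whole skeleton arises in one step from two aromatic pieces, O1 needs no protection, and the route would be clearly shorter. In step economy it is better than the adopted plan.
- Weak points: the ring expansion is well developed for nitrogen heterocycles but not for benzofurans, where the product is an electrophilic pyrylium salt. A chlorodiazirine on a tetra-oxygenated arene is expected to be labile and its carbene less electrophilic. C3 is set afterwards by hydrogenation of a trisubstituted olefin next to an ortho-methoxyaryl group, a case in which selectivity is hard to predict.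
- Comparison: two uncertain steps stand in series, one of them the stereo-determining step. The adopted plan is longer, but each step has close precedent and the configuration comes from a substrate-controlled 1,2-shift.

Key step: step 8

Remark: the target is read as (3S); the sense of induction is taken from the established rule that an (R,R)-configured C2-symmetric diol boronic ester gives the (αS)-α-chloro boronic ester.

## Route

Step 1
Reactants: 1 potassium (bromomethyl)trifluoroborate; 2 (1R,2R)-1,2-dicyclohexylethane-1,2-diol
Product: 3 (4R,5R)-2-(bromomethyl)-4,5-dicyclohexyl-1,3,2-dioxaborolane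
Conditions: TMSCl, MeCN, rt
Reagents that add atoms: none
Why: Fluoride abstraction by the silyl chloride turns the trifluoroborate into a dihaloborane that the diol esterifies in the same flask (trifluoroborate-to-boronic-ester exchange); the carbinol carbons are not touched, and no acid-sensitive group is present yet.

Step 2
Reactants: 3 (4R,5R)-2-(bromomethyl)-4,5-dicyclohexyl-1,3,2-dioxaborolane
Product: 4 (4R,5R)-4,5-dicyclohexyl-2-[(4-methoxybenzyloxy)methyl]-1,3,2-dioxaborolane
Conditions: 4-MeOC6H4CH2OH, NaH, THF, 0 °C; then 3, DMSO, rt
Reagents that add atoms: 4-methoxybenzyl alcohol, COc1ccc(CO)cc1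
Why: The alkoxide adds to boron and the alkoxy group then shifts from boron to carbon with loss of bromide (alkoxide displacement on an α-halo boronic ester); DMSO speeds the shift and the diol ester is stable to alkoxide.

Step 3
Reactants: 5 2,6-dimethoxyphenol
Product: 6 2-(benzyloxy)-1,3-dimethoxybenzene
Conditions: BnBr, K2CO3, DMF, 60 °C
Reagents that add atoms: benzyl bromide, BrCc1ccccc1
Why: Williamson etherification of the phenol; the benzyl group marks the oxygen that becomes the 3'-OH and keeps the arene symmetric.

Step 4
Reactants: 6 2-(benzyloxy)-1,3-dimethoxybenzene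
Product: 7 3-(benzyloxy)-1,5-dibromo-2,4-dimethoxybenzene
Conditions: NBS (2 equiv), MeCN, 0 °C to rt
Reagents that add atoms: N-bromosuccinimide, O=C1CCC(=O)N1Br
Why: Electrophilic aromatic bromination; the two equivalent positions that are ortho to one methoxy group and para to the other are activated, whereas the position para to the twisted benzyloxy group is not, so only one dibromide can form.

Step 5
Reactants: 7 3-(benzyloxy)-1,5-dibromo-2,4-dimethoxybenzene
Product: 10 3-(benzyloxy)-5-bromo-2,4-dimethoxyphenol, via aryllithium 8 (not isolated), via dimethyl arylboronate 9 (not isolated)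
Conditions: n-BuLi (1 equiv), THF, −78 °C; B(OMe)3, −78 to 0 °C; then H2O2, AcOH, 0 °C to rt
Reagents that add atoms: hydrogen peroxide, OO
Why: Bromine–lithium exchange at one of two equivalent bromides gives 8, which is trapped as 9 and oxidised with retention at the aryl carbon (borylation–oxidation); symmetry removes any regiochemical question, and the remaining bromine is meta to lithium, so no aryne can form.

Step 6
Reactants: 10 3-(benzyloxy)-5-bromo-2,4-dimethoxyphenol
Product: 11 3-(benzyloxy)-1-bromo-2,4,5-trimethoxybenzene
Conditions: MeI, K2CO3, acetone, reflux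
Reagents that add atoms: iodomethane, CI
Why: O-Methylation of the phenol (Williamson etherification) completes the 2,4,5-trimethoxy pattern with the benzyl ether on the inner oxygen.

Step 7
Reactants: 11 3-(benzyloxy)-1-bromo-2,4,5-trimethoxybenzene
Product: 12 [3-(benzyloxy)-2,4,5-trimethoxyphenyl]magnesium bromide
Conditions: Mg turnings, LiCl, THF, rt; titrated and used as solution
Reagents that add atoms: magnesium, [Mg]
Why: Direct insertion of magnesium into the aryl bromide (Grignard formation), assisted by LiCl; the ether groups are inert.

Step 8
Reactants: 4 (4R,5R)-4,5-dicyclohexyl-2-[(4-methoxybenzyloxy)methyl]-1,3,2-dioxaborolane; 12 [3-(benzyloxy)-2,4,5-trimethoxyphenyl]magnesium bromide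
Product: 14 (4R,5R)-2-[(1S)-1-(3-benzyloxy-2,4,5-trimethoxyphenyl)-2-(4-methoxybenzyloxy)ethyl]-4,5-dicyclohexyl-1,3,2-dioxaborolane, via α-chloro boronic ester 13 (not isolated)
Conditions: CH2Cl2, n-BuLi, THF, −100 °C; 4; ZnCl2 (1 equiv), −100 °C to rt; then 12 (excess), THF, −78 °C to rt
Reagents that add atoms: dichloromethane, ClCCl
Why: This is a Matteson homologation followed by Grignard displacement of the α-chloride, the closest known reaction type being the chain extension of chiral alkoxymethyl boronic esters with LiCHCl2 and ZnCl2. LiCHCl2 adds to the trigonal boron of 4 to give a tetracoordinate borate; ZnCl2 binds a dioxaborolane oxygen and one of the two diastereotopic chlorides, and the (4-methoxybenzyloxy)methyl group shifts from boron to carbon anti to that chloride, forming C2–C3 and the (S)-chloride 13. The C2-symmetric (R,R)-diol decides which chloride leaves, and the rule (R,R)-diol to (αS)-chloride applies because the order Cl > C > B at the new centre is the same as for alkyl groups. ZnCl2 also binds free chloride, which would otherwise epimerise 13. The aryl Grignard reagent 12 then adds to boron and the aryl group shifts with inversion at carbon, displacing the second chloride and forming C3–C1'; the descriptor stays (S) because the aryl carbon ranks below the CH2O carbon. No ring closes. The step needs diastereoselection in the first shift, secured by the diol, and stereospecificity in the second, secured by the concerted antiperiplanar shift. The ether oxygen two atoms from boron is a poor leaving group, so β-elimination should not compete.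

Step 9
Reactants: 14 (4R,5R)-2-[(1S)-1-(3-benzyloxy-2,4,5-trimethoxyphenyl)-2-(4-methoxybenzyloxy)ethyl]-4,5-dicyclohexyl-1,3,2-dioxaborolane
Product: 15 (4R,5R)-2-[(2S)-2-(3-benzyloxy-2,4,5-trimethoxyphenyl)-3-(4-methoxybenzyloxy)propyl]-4,5-dicyclohexyl-1,3,2-dioxaborolane
Conditions: ICH2Cl, n-BuLi, THF, −78 °C to rt
Reagents that add atoms: chloroiodomethane, ClCI
Why: Matteson one-carbon homologation: LiCH2Cl, formed by iodine–lithium exchange in the presence of 14, adds to boron and the secondary benzylic carbon shifts to the CH2 carbon with loss of chloride; the shift goes with retention at C3, so the configuration is kept and C4 is in place.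

Step 10
Reactants: 15 (4R,5R)-2-[(2S)-2-(3-benzyloxy-2,4,5-trimethoxyphenyl)-3-(4-methoxybenzyloxy)propyl]-4,5-dicyclohexyl-1,3,2-dioxaborolane
Product: 16 potassium [(2S)-2-(3-benzyloxy-2,4,5-trimethoxyphenyl)-3-(4-methoxybenzyloxy)propyl]trifluoroborate
Conditions: KHF2, MeOH/H2O, rt
Reagents that add atoms: potassium hydrogen difluoride, [K+].F[H-]F
Why: Fluoride displaces the diol from boron and gives the air-stable trifluoroborate, the form of a primary alkylboron that transmetallates reliably; C3 is remote from boron and the diol is recovered.

Step 11
Reactants: 17 2-methoxybenzene-1,3-diol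
Product: 18 2-methoxy-1,3-bis(methoxymethoxy)benzene
Conditions: NaH, MOMCl, DMF, 0 °C to rt
Reagents that add atoms: chloromethyl methyl ether, COCCl
Why: Double O-alkylation of the resorcinol (acetal protection); both hydroxyls are treated alike, so the symmetry of 17 is kept and no statistical monoprotection is needed.

Step 12
Reactants: 18 2-methoxy-1,3-bis(methoxymethoxy)benzene
Product: 19 1-bromo-3-methoxy-2,4-bis(methoxymethoxy)benzene
Conditions: NBS (1 equiv), MeCN, 0 °C
Reagents that add atoms: N-bromosuccinimide, O=C1CCC(=O)N1Br
Why: Electrophilic bromination ortho to one acetal oxygen and para to the other; the two such positions are equivalent and the third free position is meta to both, so one monobromide should result.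

Step 13
Reactants: 16 potassium [(2S)-2-(3-benzyloxy-2,4,5-trimethoxyphenyl)-3-(4-methoxybenzyloxy)propyl]trifluoroborate; 19 1-bromo-3-methoxy-2,4-bis(methoxymethoxy)benzene
Product: 20 1-[(2S)-2-(3-benzyloxy-2,4,5-trimethoxyphenyl)-3-(4-methoxybenzyloxy)propyl]-3-methoxy-2,4-bis(methoxymethoxy)benzene
Conditions: Pd(OAc)2, RuPhos, K2CO3, toluene/H2O, 85 °C
Reagents that add atoms: none
Why: B-alkyl Suzuki–Miyaura coupling of a primary alkyltrifluoroborate with an aryl bromide forms C4–C4a; the bulky, electron-rich phosphine speeds oxidative addition into the electron-rich bromide and reductive elimination ahead of β-hydride elimination, and C3 takes no part.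

Step 14
Reactants: 20 1-[(2S)-2-(3-benzyloxy-2,4,5-trimethoxyphenyl)-3-(4-methoxybenzyloxy)propyl]-3-methoxy-2,4-bis(methoxymethoxy)benzene
Product: 21 (2S)-2-(3-benzyloxy-2,4,5-trimethoxyphenyl)-3-(2,4-dihydroxy-3-methoxyphenyl)propan-1-ol
Conditions: TFA, Et3SiH, CH2Cl2, 0 °C to rt; then K2CO3, MeOH
Reagents that add atoms: none
Why: Acidolysis: the 4-methoxybenzyl ether and both aryl methoxymethyl acetals ionise in TFA while the aryl benzyl ether does not; the silane reduces the cations before they can alkylate the electron-rich rings, and the basic methanol work-up cleaves any trifluoroacetate or silyl ether on the primary alcohol.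

Step 15
Reactants: 21 (2S)-2-(3-benzyloxy-2,4,5-trimethoxyphenyl)-3-(2,4-dihydroxy-3-methoxyphenyl)propan-1-ol
Product: 22 (3S)-3-(3-benzyloxy-2,4,5-trimethoxyphenyl)-8-methoxychroman-7-ol
Conditions: PPh3, DIAD, THF (dilute), 0 °C to rt
Reagents that add atoms: none
Why: Intramolecular Mitsunobu etherification: the primary alcohol is activated as its oxyphosphonium salt and displaced by the ortho phenol in a 6-exo-tet closure that forms O1–C2 and ring C; the 7-OH cannot reach C2, and the reacting carbon is not stereogenic, so C3 is untouched.

Step 16
Reactants: 22 (3S)-3-(3-benzyloxy-2,4,5-trimethoxyphenyl)-8-methoxychroman-7-ol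
Product: 23 (3S)-3-(3-hydroxy-2,4,5-trimethoxyphenyl)-8-methoxychroman-7-ol
Conditions: H2 (1 atm), Pd/C, EtOAc/MeOH, rt
Reagents that add atoms: none
Why: Hydrogenolysis of the aryl benzyl ether under neutral conditions; the chroman has no benzylic C–O bond, so nothing else should be reduced.

## Compound list

1 | potassium (bromomethyl)trifluoroborate | [K+].BrC[B-](F)(F)F | starting material
2 | (1R,2R)-1,2-dicyclohexylethane-1,2-diol | O[C@H](C1CCCCC1)[C@H](O)C1CCCCC1 | starting material
3 | (4R,5R)-2-(bromomethyl)-4,5-dicyclohexyl-1,3,2-dioxaborolane | BrCB1O[C@H](C2CCCCC2)[C@@H](C2CCCCC2)O1 | intermediate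
4 | (4R,5R)-4,5-dicyclohexyl-2-[(4-methoxybenzyloxy)methyl]-1,3,2-dioxaborolane | COc1ccc(COCB2O[C@H](C3CCCCC3)[C@@H](C3CCCCC3)O2)cc1 | intermediate
5 | 2,6-dimethoxyphenol | COc1cccc(OC)c1O | starting material
6 | 2-(benzyloxy)-1,3-dimethoxybenzene | COc1cccc(OC)c1OCc1ccccc1 | intermediate
7 | 3-(benzyloxy)-1,5-dibromo-2,4-dimethoxybenzene | COc1c(Br)cc(Br)c(OC)c1OCc1ccccc1 | intermediate
8 | [3-(benzyloxy)-5-bromo-2,4-dimethoxyphenyl]lithium | [Li]c1cc(Br)c(OC)c(OCc2ccccc2)c1OC | intermediate
9 | dimethyl [3-(benzyloxy)-5-bromo-2,4-dimethoxyphenyl]boronate | COB(OC)c1cc(Br)c(OC)c(OCc2ccccc2)c1OC | intermediate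
10 | 3-(benzyloxy)-5-bromo-2,4-dimethoxyphenol | COc1c(O)cc(Br)c(OC)c1OCc1ccccc1 | intermediate
11 | 3-(benzyloxy)-1-bromo-2,4,5-trimethoxybenzene | COc1cc(Br)c(OC)c(OCc2ccccc2)c1OC | intermediate
12 | [3-(benzyloxy)-2,4,5-trimethoxyphenyl]magnesium bromide | Br[Mg]c1cc(OC)c(OC)c(OCc2ccccc2)c1OC | intermediate
13 | (4R,5R)-2-[(1S)-1-chloro-2-(4-methoxybenzyloxy)ethyl]-4,5-dicyclohexyl-1,3,2-dioxaborolane | COc1ccc(COC[C@@H](Cl)B2O[C@H](C3CCCCC3)[C@@H](C3CCCCC3)O2)cc1 | intermediate
14 | (4R,5R)-2-[(1S)-1-(3-benzyloxy-2,4,5-trimethoxyphenyl)-2-(4-methoxybenzyloxy)ethyl]-4,5-dicyclohexyl-1,3,2-dioxaborolane | COc1ccc(COC[C@H](c2cc(OC)c(OC)c(OCc3ccccc3)c2OC)B2O[C@H](C3CCCCC3)[C@@H](C3CCCCC3)O2)cc1 | intermediate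
15 | (4R,5R)-2-[(2S)-2-(3-benzyloxy-2,4,5-trimethoxyphenyl)-3-(4-methoxybenzyloxy)propyl]-4,5-dicyclohexyl-1,3,2-dioxaborolane | COc1ccc(COC[C@H](c2cc(OC)c(OC)c(OCc3ccccc3)c2OC)CB2O[C@H](C3CCCCC3)[C@@H](C3CCCCC3)O2)cc1 | intermediate
16 | potassium [(2S)-2-(3-benzyloxy-2,4,5-trimethoxyphenyl)-3-(4-methoxybenzyloxy)propyl]trifluoroborate | [K+].COc1ccc(COC[C@H](c2cc(OC)c(OC)c(OCc3ccccc3)c2OC)C[B-](F)(F)F)cc1 | intermediate
17 | 2-methoxybenzene-1,3-diol | COc1c(O)cccc1O | starting material
18 | 2-methoxy-1,3-bis(methoxymethoxy)benzene | COCOc1cccc(OCOC)c1OC | intermediate
19 | 1-bromo-3-methoxy-2,4-bis(methoxymethoxy)benzene | COCOc1ccc(Br)c(OCOC)c1OC | intermediate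
20 | 1-[(2S)-2-(3-benzyloxy-2,4,5-trimethoxyphenyl)-3-(4-methoxybenzyloxy)propyl]-3-methoxy-2,4-bis(methoxymethoxy)benzene | COc1ccc(COC[C@H](c2cc(OC)c(OC)c(OCc3ccccc3)c2OC)Cc2ccc(OCOC)c(OC)c2OCOC)cc1 | intermediate
21 | (2S)-2-(3-benzyloxy-2,4,5-trimethoxyphenyl)-3-(2,4-dihydroxy-3-methoxyphenyl)propan-1-ol | OC[C@H](c1cc(OC)c(OC)c(OCc2ccccc2)c1OC)Cc1ccc(O)c(OC)c1O | intermediate
22 | (3S)-3-(3-benzyloxy-2,4,5-trimethoxyphenyl)-8-methoxychroman-7-ol | COc1cc([C@H]2COc3c(ccc(O)c3OC)C2)c(OC)c(OCc2ccccc2)c1OC | intermediate
23 | (3S)-3-(3-hydroxy-2,4,5-trimethoxyphenyl)-8-methoxychroman-7-ol | COc1cc([C@H]2COc3c(ccc(O)c3OC)C2)c(OC)c(O)c1OC | target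

## Step count and risks

Total: 16 steps (2 for the boron piece, 5 for ring B, 2 for ring A, 7 from the key step to the target). Longest linear sequence: 12 steps, from 5 to 23 through steps 3–10 and 13–16.

**Step 8 (key step).** Three things can go wrong:
- loss of diastereocontrol in the first shift, or epimerisation of the α-chloride by free chloride, because the ether oxygen competes with the dioxaborolane oxygen for zinc;
- slow arylation, because part of the Grignard reagent is converted into a less reactive arylzinc by the ZnCl2 left in the flask;
- β-elimination of the alkoxide from the borate.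

Epimers at C3 are diastereomers as long as the diol is on boron, so the outcome can be judged and improved at 14 or 15. Fallback, from 12 to 16, with C3 set by a catalyst instead of by the diol. The Grignard reagent 12 would be cross-coupled (PdCl2(dppf), THF) with 2-bromoallyl 4-methoxybenzyl ether F1, made from 2,3-dibromopropene and sodium 4-methoxybenzyl oxide. This would give the 1,1-disubstituted alkene 3-(benzyloxy)-2,4,5-trimethoxy-1-[3-(4-methoxybenzyloxy)prop-1-en-2-yl]benzene F2. Enantioselective anti-Markovnikov hydroboration (CuCl, DTBM-SEGPHOS of the handedness that gives the S product, KOtBu, HBpin) would give the pinacol boronic ester F3. KHF2 then leads back to 16.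

**Step 13 (with step 10).** Slow transmetallation of the β-branched alkylboron and β-hydride elimination from the alkylpalladium intermediate are the main dangers, and the hindered diol may be released incompletely in step 10. Fallback, from 15 to 20, which bypasses both steps by changing the metal. Oxidation of 15 (NaBO3·4H2O, THF/H2O) would give the alcohol (2R)-2-(3-benzyloxy-2,4,5-trimethoxyphenyl)-3-(4-methoxybenzyloxy)propan-1-ol F4. I2, PPh3 and imidazole convert it into the iodide F5, and zinc dust with LiCl in THF gives the alkylzinc iodide F6. Negishi coupling of F6 with 19 (Pd(OAc)2, SPhos, THF) then gives 20.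

**Step 14.** The danger is alkylation of the electron-rich rings by the 4-methoxybenzyl or methoxymethyl cation before the silane intercepts them, together with partial loss of the aryl benzyl ether. Fallback, from 20 to 23, with a different order of unmasking. HCl in MeOH/THF would remove only the acetals and give the diphenol F7. Hydrogenolysis over Pd(OH)2/C then removes the benzyl and 4-methoxybenzyl groups together and gives the triphenol alcohol F8. A Mitsunobu closure (PPh3, DIAD, dilute THF) as the last step leads directly to 23.

**Step 15.** Intermolecular etherification through the free 7-OH, alkylation of the reduced azodicarboxylate, or elimination from the oxyphosphonium salt may compete with ring closure. Fallback, from 21 to 22, in two steps. CBr4 and PPh3 would convert the primary alcohol into the bromide F9. K2CO3 in dilute DMF then closes ring C by intramolecular Williamson etherification to give 22.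

## Further compounds

F1 | step 8 | 2-bromoallyl 4-methoxybenzyl ether | C=C(Br)COCc1ccc(OC)cc1
F2 | step 8 | 3-(benzyloxy)-2,4,5-trimethoxy-1-[3-(4-methoxybenzyloxy)prop-1-en-2-yl]benzene | C=C(COCc1ccc(OC)cc1)c1cc(OC)c(OC)c(OCc2ccccc2)c1OC
F3 | step 8 | 2-[(2S)-2-(3-benzyloxy-2,4,5-trimethoxyphenyl)-3-(4-methoxybenzyloxy)propyl]-4,4,5,5-tetramethyl-1,3,2-dioxaborolane | COc1ccc(COC[C@H](c2cc(OC)c(OC)c(OCc3ccccc3)c2OC)CB2OC(C)(C)C(C)(C)O2)cc1
F4 | step 13 | (2R)-2-(3-benzyloxy-2,4,5-trimethoxyphenyl)-3-(4-methoxybenzyloxy)propan-1-ol | COc1ccc(COC[C@H](c2cc(OC)c(OC)c(OCc3ccccc3)c2OC)CO)cc1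
F5 | step 13 | 3-(benzyloxy)-1-[(2S)-1-iodo-3-(4-methoxybenzyloxy)propan-2-yl]-2,4,5-trimethoxybenzene | COc1ccc(COC[C@H](c2cc(OC)c(OC)c(OCc3ccccc3)c2OC)CI)cc1
F6 | step 13 | [(2S)-2-(3-benzyloxy-2,4,5-trimethoxyphenyl)-3-(4-methoxybenzyloxy)propyl]zinc iodide | COc1ccc(COC[C@H](c2cc(OC)c(OC)c(OCc3ccccc3)c2OC)C[Zn]I)cc1
F7 | step 14 | 4-[(2S)-2-(3-benzyloxy-2,4,5-trimethoxyphenyl)-3-(4-methoxybenzyloxy)propyl]-2-methoxybenzene-1,3-diol | COc1ccc(COC[C@H](c2cc(OC)c(OC)c(OCc3ccccc3)c2OC)Cc2ccc(O)c(OC)c2O)cc1
F8 | step 14 | 4-[(2S)-3-hydroxy-2-(3-hydroxy-2,4,5-trimethoxyphenyl)propyl]-2-methoxybenzene-1,3-diol | OC[C@H](c1cc(OC)c(OC)c(O)c1OC)Cc1ccc(O)c(OC)c1O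
F9 | step 15 | 4-[(2S)-2-(3-benzyloxy-2,4,5-trimethoxyphenyl)-3-bromopropyl]-2-methoxybenzene-1,3-diol | BrC[C@H](c1cc(OC)c(OC)c(OCc2ccccc2)c1OC)Cc1ccc(O)c(OC)c1O
A1 | alternative 1 | methyl 2-diazo-2-{4,5-dimethoxy-2-[(3-methoxy-2-pivaloyloxy-4-triisopropylsilyloxyphenyl)methoxy]-3-(triisopropylsilyloxy)phenyl}acetate | COC(=O)C(=[N+]=[N-])c1cc(OC)c(OC)c(O[Si](C(C)C)(C(C)C)C(C)C)c1OCc1ccc(O[Si](C(C)C)(C(C)C)C(C)C)c(OC)c1OC(=O)C(C)(C)C
A2 | alternative 1 | methyl (2S,3R)-cis-5,6-dimethoxy-2-[3-methoxy-2-(pivaloyloxy)-4-(triisopropylsilyloxy)phenyl]-7-(triisopropylsilyloxy)-2,3-dihydro-1-benzofuran-3-carboxylate | COC(=O)[C@H]1[C@@H](c3ccc(O[Si](C(C)C)(C(C)C)C(C)C)c(OC)c3OC(=O)C(C)(C)C)Oc2c(O[Si](C(C)C)(C(C)C)C(C)C)c(OC)c(OC)cc12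
A3 | alternative 2 | 4-{(E)-2-[(3S)-7-(benzyloxy)-8-methoxychroman-3-yl]ethenyl}-2-isopropoxy-3,4-dimethoxycyclobut-2-en-1-one | O=C1C(OC(C)C)=C(OC)C1(OC)/C=C/[C@H]1COc2c(ccc(OCc3ccccc3)c2OC)C1
A4 | alternative 2 | 6-[(3S)-7-(benzyloxy)-8-methoxychroman-3-yl]-2-isopropoxy-3,4-dimethoxyphenol | Oc1c(OC(C)C)c(OC)c(OC)cc1[C@H]1COc2c(ccc(OCc3ccccc3)c2OC)C1
A5 | alternative 3 | 3-[3-(benzyloxy)-2,4,5-trimethoxyphenyl]-3-chloro-3H-diazirine | ClC1(N=N1)c1cc(OC)c(OC)c(OCc2ccccc2)c1OC
A6 | alternative 3 | 6-(benzyloxy)-7-methoxy-1-benzofuran | COc1c(OCc2ccccc2)ccc2ccoc12
A7 | alternative 3 | 7-(benzyloxy)-3-[3-(benzyloxy)-2,4,5-trimethoxyphenyl]-8-methoxy-1-benzopyrylium chloride | COc1c(OCc2ccccc2)ccc2cc(-c3cc(OC)c(OC)c(OCc4ccccc4)c3OC)c[o+]c12.[Cl-]
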